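The constants split into two groups, those of the acid and those of the carbon chemistry, and they rank what happens in this flask from fastest to slowest.

    target → over-reaction product (k1 = 0.32 min⁻¹)
    electrophile + target → side product (k2 = 1.1 L mol⁻¹ min⁻¹)
    acid set free + free base ⇌ salt of the base (K3 = 9.8 L mol⁻¹, k3 = 0.59 L mol⁻¹ min⁻¹)
    nucleophile + acid set free ⇌ protonated nucleophile, settled at all times (K4 = 1100 L mol⁻¹)
    electrophile + protic impurity → quenched substrate (k5 = 1.3 L mol⁻¹ min⁻¹)
    electrophile + nucleophile → acid set free + target (k6 = 0.13 L mol⁻¹ min⁻¹)

electrophile 2.0 M; nucleophile 1.10 equiv; free base 0.300 equiv; protic impurity 0.0400 M; time 12 min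

1. part of the electrophile that has reacted at 12 min
2. share of the unused nucleophile that is free and not bound as protonated nucleophile, at 12 min

- in percentages every species weighs as the electrophile in it: one side product counts as two
- run time (flask): 12 min

On the first rung, kept at balance, the acid set free finds a partner. K[nucleophile] at the start is 2400, while K[free base] is 5.9, so I book each acid to the nucleophile, and each coupling costs two nucleophiles. I therefore keep 1.10 M as the coupling ceiling, the extent of coupling the nucleophile pays for at two apiece, which is half of the charged [nucleophile].

Next comes the protic impurity, with a half-life of 0.267 min under the charged electrophile, and it takes 0.0400 M of electrophile, leaving 1.96 M. Target follows: at [electrophile] of half the charge its half-life is 0.488 min, so I hold it near steady state, and at that [electrophile] 77.5% of it goes on to side product. Each coupling thus burns 1.77 electrophiles, and I call this the price.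

Coupling, with a starting half-life of 2.42 min, is the slowest of these rungs, the rate-limiting step. The electrophile's own ceiling, 1.11 M, nearly equals the nucleophile's, so the rate goes as the square of the distance to one ceiling, which integrates in closed form. The extent is the ceiling times θ/(1+θ), where θ, the product of 2, the price, the coupling constant, the ceiling and the time, is 6.09. That gives 0.945 M, so I commit to c = 85.8% and fr = 24.7%.

The forecast stands lower than I do, at 84.2% and 23.6%, saying “each coupling costs two nucleophiles”. The simulation gives 85.0% and 23.3%.

In this flask at 12 min, electrophile has a half-life of 18 min by coupling and 30 min by the step into side product, so coupling is the faster. Side product in this flask then holds 70.1% of the electrophile charged. Protonated nucleophile in this flask reads 0.951 M, under the ceiling. A neighbour flask with 0.660 equiv of nucleophile has a ceiling of 0.660 M and holds 0.620 M of protonated nucleophile at 12.0 min. My price puts its electrophile used at that ceiling at 60.6%, and it reads 59.9%, with 4.5% of its nucleophile left.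

(All constants belong to no real substance; the rest is arithmetic.)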